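## Retrosynthetic overview

1. Target ⇐ macrocyclic ketone: the exocyclic C=CH2 is a masked C=O, installed last by non-basic methylenation.
2. Macrocyclic ketone ⇐ open-chain γ-keto aldehyde phosphonate: the only ring (the 14-membered carbocycle) is closed at the (Z)-enoate by intramolecular Still–Gennari olefination.
3. γ-Keto aldehyde ⇐ enal + acyl donor: the ring–side-chain bond (a dissonant 1,4-dicarbonyl) is cut as enal β-carbon plus a nucleophilic acyl unit. This catalytic asymmetric conjugate acylation sets the only stereocentre.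
4. Enal ⇐ nerylacetone (brings the Z-olefin) by alkyne formation, Zr-carboalumination/oxirane opening (E-olefin), phosphonoacetate alkylation and cross-metathesis. Acyl donor ⇐ 1,1-dimethoxyacetone + prenyl bromide (hydration, then 1:1:1 Hantzsch condensation with ethyl acetoacetate and ethyl 3-aminocrotonate).

Assumption 1: nerylacetone is bought as the pure (5Z)-isomer (commercial aroma chemical).
Assumption 2: the phosphonate-bearing carbon is racemic (2RS) wherever it occurs; it becomes sp2 in step 10.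
Assumption 3: only discrete neutral compounds formed in separate operations of a telescoped step are numbered; enolates, ate complexes, iminium ions and the transient species inside a single condensation appear only in the Conditions/Why lines.

## Route

Step 1
Reactants: 1 (5Z)-6,10-dimethylundeca-5,9-dien-2-one (nerylacetone)
Product: 3 (5Z)-6,10-dimethylundeca-5,9-dien-1-yne, via enol phosphate 2 (not isolated)
Conditions: LDA (1.05 equiv), THF, −78 °C; ClP(O)(OEt)2, −78 → 23 °C; then LDA (2.3 equiv), −78 → 23 °C; H2O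
Reagents that add atoms: none
Why: Negishi methyl-ketone-to-alkyne conversion: kinetic deprotonation at CH3, O-phosphorylation and LDA-induced β-elimination of diethyl phosphate give the terminal alkyne without touching the Z-olefin.

Step 2
Reactants: 3 (5Z)-6,10-dimethylundeca-5,9-dien-1-yne
Product: 5 (3E,7Z)-4,8,12-trimethyltrideca-3,7,11-trien-1-ol, via alkenylalane 4 (not isolated)
Conditions: Me3Al (2.5 equiv), Cp2ZrCl2 (25 mol%), CH2Cl2, 23 °C; then n-BuLi (1 equiv, forms the lithium alanate), THF/hexane, −78 °C; ethylene oxide, −78 → 0 °C; aq. HCl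
Reagents that add atoms: trimethylaluminium C[Al](C)C; ethylene oxide C1CO1
Why: Negishi Zr-catalysed methylalumination is a syn addition that puts CH3 on the internal and Al on the terminal alkyne carbon, and the alanate opens oxirane with retention, so the new trisubstituted olefin is E.

Step 3
Reactants: 5 (3E,7Z)-4,8,12-trimethyltrideca-3,7,11-trien-1-ol
Product: 6 (6Z,10E)-13-iodo-2,6,10-trimethyltrideca-2,6,10-triene
Conditions: I2, PPh3, imidazole, CH2Cl2, 0 → 23 °C
Reagents that add atoms: iodine II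
Why: Garegg–Samuelsson (Appel-type) iodination, an SN2 displacement of the alkoxyphosphonium by iodide at a primary carbon.

Step 4
Reactants: 6 (6Z,10E)-13-iodo-2,6,10-trimethyltrideca-2,6,10-triene; 7 methyl 2-[bis(2,2,2-trifluoroethoxy)phosphoryl]acetate
Product: 8 methyl (2RS,5E,9Z)-2-[bis(2,2,2-trifluoroethoxy)phosphoryl]-6,10,14-trimethylpentadeca-5,9,13-trienoate
Conditions: 7 (1.5 equiv), NaH, DMF, 0 °C; then 6, 0 → 45 °C
Reagents that add atoms: none
Why: SN2 C-alkylation of the sodium phosphonoacetate carbanion by the primary iodide; the new P-bearing carbon is racemic and irrelevant.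

Step 5
Reactants: 8 methyl (2RS,5E,9Z)-2-[bis(2,2,2-trifluoroethoxy)phosphoryl]-6,10,14-trimethylpentadeca-5,9,13-trienoate; 9 (2E)-but-2-enal
Product: 10 methyl (2RS,5E,9Z,13E)-2-[bis(2,2,2-trifluoroethoxy)phosphoryl]-6,10-dimethyl-15-oxopentadeca-5,9,13-trienoate
Conditions: 9 (10 equiv), Hoveyda–Grubbs II (5 mol%), CH2Cl2, 40 °C
Reagents that add atoms: none
Why: Olefin cross-metathesis: the gem-dimethyl terminus is the only sterically accessible trisubstituted olefin, and the electron-poor partner gives the (E)-enal while the two internal trisubstituted olefins stay untouched.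

Step 6
Reactants: 11 1,1-dimethoxypropan-2-one; 12 1-bromo-3-methylbut-2-ene
Product: 13 1,1-dimethoxy-6-methylhept-5-en-2-one
Conditions: LDA, THF, −78 °C; then 12, −78 → 0 °C
Reagents that add atoms: none
Why: Kinetic lithium enolate alkylation: LDA deprotonates the CH3 side of the ketone and the enolate displaces the allylic bromide by SN2.

Step 7
Reactants: 13 1,1-dimethoxy-6-methylhept-5-en-2-one
Product: 14 6-hydroxy-1,1-dimethoxy-6-methylheptan-2-one
Conditions: Co(acac)2 (10 mol%), PhSiH3 (2 equiv), O2 (1 atm), THF, 23 °C; aq. Na2S2O3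
Reagents that add atoms: dioxygen O=O
Why: Mukaiyama hydration: Co–H hydrogen-atom transfer to the trisubstituted olefin gives the tertiary radical, which is trapped by O2 and reduced to the Markovnikov tertiary alcohol; ketone and acetal are inert.

Step 8
Reactants: 14 6-hydroxy-1,1-dimethoxy-6-methylheptan-2-one; 15 ethyl (2Z)-3-aminobut-2-enoate; 16 ethyl 3-oxobutanoate
Product: 18 diethyl 4-(5-hydroxy-5-methylhexanoyl)-2,6-dimethyl-1,4-dihydropyridine-3,5-dicarboxylate, via ketoaldehyde 17 (not isolated)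
Conditions: Dowex 50WX8 (H+ form), THF/H2O, 60 °C; filter off the resin; then 15 (1.0 equiv), 16 (1.0 equiv), EtOH, 60 °C, in the dark
Reagents that add atoms: none
Why: Acid-resin hydrolysis unmasks the glyoxal, whose aldehyde carbon (more electrophilic than the ketone) enters a three-component Hantzsch dihydropyridine synthesis with one β-ketoester and one enaminoester (1:1:1, two waters lost) to give the 4-acyl-1,4-dihydropyridine.

Step 9
Reactants: 10 methyl (2RS,5E,9Z,13E)-2-[bis(2,2,2-trifluoroethoxy)phosphoryl]-6,10-dimethyl-15-oxopentadeca-5,9,13-trienoate; 18 diethyl 4-(5-hydroxy-5-methylhexanoyl)-2,6-dimethyl-1,4-dihydropyridine-3,5-dicarboxylate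
Product: 19 methyl (2RS,5E,9Z,13R)-2-[bis(2,2,2-trifluoroethoxy)phosphoryl]-18-hydroxy-6,10,18-trimethyl-14-oxo-13-(2-oxoethyl)nonadeca-5,9-dienoate
Conditions: 18 (1.5 equiv), (S)-2-{bis[3,5-bis(trifluoromethyl)phenyl][(trimethylsilyl)oxy]methyl}pyrrolidine (20 mol%), CF3CO2H (40 mol%), MeCN, 460 nm LEDs, 20 °C; aq. work-up
Reagents that add atoms: none
Why: Iminium-ion organocatalysis merged with a photochemically generated acyl radical (radical Stetter-type conjugate acylation): excited 18 releases the nucleophilic 5-hydroxy-5-methylhexanoyl radical, which adds to C13 of the (E)-iminium ion of 10 on the Re face, anti to the CAr2(OTMS) group of the (S)-catalyst, and reduction/hydrolysis of the adduct gives the 13R γ-keto aldehyde.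

Step 10
Reactants: 19 methyl (2RS,5E,9Z,13R)-2-[bis(2,2,2-trifluoroethoxy)phosphoryl]-18-hydroxy-6,10,18-trimethyl-14-oxo-13-(2-oxoethyl)nonadeca-5,9-dienoate
Product: 20 methyl (1Z,4R,7Z,11E)-4-(5-hydroxy-5-methylhexanoyl)-7,11-dimethylcyclotetradeca-1,7,11-triene-1-carboxylate
Conditions: KHMDS (1.05 equiv, added over 3 h to 19), 18-crown-6 (5 equiv), THF (0.001 M), −78 → −20 °C
Reagents that add atoms: none
Why: Intramolecular Still–Gennari (Z-selective Horner–Wadsworth–Emmons) olefination under high dilution: the phosphonate C–H is by far the most acidic site, and the trifluoroethyl phosphonate eliminates under kinetic control to the (Z)-enoate, which is also the ring-trans geometry of the 14-membered ring; C4 is untouched.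

Step 11
Reactants: 20 methyl (1Z,4R,7Z,11E)-4-(5-hydroxy-5-methylhexanoyl)-7,11-dimethylcyclotetradeca-1,7,11-triene-1-carboxylate
Product: 21 methyl (1Z,4R,7Z,11E)-4-(6-hydroxy-6-methylhept-1-en-2-yl)-7,11-dimethylcyclotetradeca-1,7,11-triene-1-carboxylate
Conditions: Lombardo reagent (Zn/CH2Br2/TiCl4 pre-formed in THF, ca. 5 equiv), CH2Cl2, 0 → 23 °C; aq. NaHCO3
Reagents that add atoms: dibromomethane BrCBr
Why: Takai–Lombardo methylenation: the non-basic gem-dimetallic CH2 reagent methylenates the ketone chemoselectively beside the enoate and the free tertiary alcohol without enolising the adjacent stereocentre.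

## Compound list

1 | (5Z)-6,10-dimethylundeca-5,9-dien-2-one (nerylacetone) | CC(=O)CC/C=C(/C)CCC=C(C)C | starting material
2 | diethyl (5Z)-6,10-dimethylundeca-1,5,9-trien-2-yl phosphate | C=C(OP(=O)(OCC)OCC)CC/C=C(/C)CCC=C(C)C | intermediate (not isolated)
3 | (5Z)-6,10-dimethylundeca-5,9-dien-1-yne | C#CCC/C=C(/C)CCC=C(C)C | intermediate
4 | dimethyl[(1E,5Z)-2,6,10-trimethylundeca-1,5,9-trien-1-yl]alumane | C[Al](C)/C=C(\C)CC/C=C(/C)CCC=C(C)C | intermediate (not isolated)
5 | (3E,7Z)-4,8,12-trimethyltrideca-3,7,11-trien-1-ol | OCC/C=C(\C)CC/C=C(/C)CCC=C(C)C | intermediate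
6 | (6Z,10E)-13-iodo-2,6,10-trimethyltrideca-2,6,10-triene | ICC/C=C(\C)CC/C=C(/C)CCC=C(C)C | intermediate
7 | methyl 2-[bis(2,2,2-trifluoroethoxy)phosphoryl]acetate | COC(=O)CP(=O)(OCC(F)(F)F)OCC(F)(F)F | starting material
8 | methyl (2RS,5E,9Z)-2-[bis(2,2,2-trifluoroethoxy)phosphoryl]-6,10,14-trimethylpentadeca-5,9,13-trienoate | COC(=O)C(CC/C=C(\C)CC/C=C(/C)CCC=C(C)C)P(=O)(OCC(F)(F)F)OCC(F)(F)F | intermediate
9 | (2E)-but-2-enal | C/C=C/C=O | starting material
10 | methyl (2RS,5E,9Z,13E)-2-[bis(2,2,2-trifluoroethoxy)phosphoryl]-6,10-dimethyl-15-oxopentadeca-5,9,13-trienoate | COC(=O)C(CC/C=C(\C)CC/C=C(/C)CC/C=C/C=O)P(=O)(OCC(F)(F)F)OCC(F)(F)F | intermediate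
11 | 1,1-dimethoxypropan-2-one | COC(OC)C(C)=O | starting material
12 | 1-bromo-3-methylbut-2-ene | CC(C)=CCBr | starting material
13 | 1,1-dimethoxy-6-methylhept-5-en-2-one | COC(OC)C(=O)CCC=C(C)C | intermediate
14 | 6-hydroxy-1,1-dimethoxy-6-methylheptan-2-one | COC(OC)C(=O)CCCC(C)(C)O | intermediate
15 | ethyl (2Z)-3-aminobut-2-enoate | CCOC(=O)/C=C(/C)N | starting material
16 | ethyl 3-oxobutanoate (ethyl acetoacetate) | CCOC(=O)CC(C)=O | starting material
17 | 6-hydroxy-6-methyl-2-oxoheptanal | CC(C)(O)CCCC(=O)C=O | intermediate (not isolated)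
18 | diethyl 4-(5-hydroxy-5-methylhexanoyl)-2,6-dimethyl-1,4-dihydropyridine-3,5-dicarboxylate | CCOC(=O)C1=C(C)NC(C)=C(C(=O)OCC)C1C(=O)CCCC(C)(C)O | intermediate
19 | methyl (2RS,5E,9Z,13R)-2-[bis(2,2,2-trifluoroethoxy)phosphoryl]-18-hydroxy-6,10,18-trimethyl-14-oxo-13-(2-oxoethyl)nonadeca-5,9-dienoate | O=CC[C@H](C(=O)CCCC(C)(C)O)CC/C(C)=C\CC/C(C)=C/CCC(P(=O)(OCC(F)(F)F)OCC(F)(F)F)C(=O)OC | intermediate
20 | methyl (1Z,4R,7Z,11E)-4-(5-hydroxy-5-methylhexanoyl)-7,11-dimethylcyclotetradeca-1,7,11-triene-1-carboxylate | O=C(CCCC(C)(C)O)[C@H]1C/C=C(\C(=O)OC)CC/C=C(\C)CC/C=C(/C)CC1 | intermediate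
21 | methyl (1Z,4R,7Z,11E)-4-(6-hydroxy-6-methylhept-1-en-2-yl)-7,11-dimethylcyclotetradeca-1,7,11-triene-1-carboxylate | C=C(CCCC(C)(C)O)[C@H]1C/C=C(\C(=O)OC)CC/C=C(\C)CC/C=C(/C)CC1 | target

## Step count and risks

Total step count: 11. Longest linear sequence: 8 (steps 1–5, 9, 10, 11); the acyl donor branch (steps 6–8) joins at step 9.

Most likely to fail, step 9 (key conjugate acylation). The risks are a β-alkyl enal bearing an acidic phosphonate, the level of ee, and acid-promoted furan formation from the 1,4-keto aldehyde; ee can be upgraded by preparative chiral chromatography of 20. Fallback: set out from 10 and use a nitroalkane as the acyl-anion equivalent. Ethyl 5-bromopentanoate with MeMgBr gives 6-bromo-2-methylhexan-2-ol F1, and NaNO2 in DMF gives 2-methyl-6-nitrohexan-2-ol F2. Michael addition of this nitro alcohol to 10 under (S)-diphenylprolinol TMS ether/benzoic acid catalysis (same Re-face delivery at C13) gives methyl (2RS,5E,9Z,13R,14RS)-2-[bis(2,2,2-trifluoroethoxy)phosphoryl]-18-hydroxy-6,10,18-trimethyl-14-nitro-13-(2-oxoethyl)nonadeca-5,9-dienoate F3. Still–Gennari ring closure (2.1 equiv KHMDS, nitronate as spectator) gives methyl (1Z,4R,7Z,11E)-4-[(1RS)-5-hydroxy-5-methyl-1-nitrohexyl]-7,11-dimethylcyclotetradeca-1,7,11-triene-1-carboxylate F4. A buffered Nef reaction (NaOMe, then TiCl3/NH4OAc) turns CH–NO2 into C=O and the sequence comes back at 20.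

Second, step 10 (macrocyclisation). The risks are oligomers, Z/E erosion, and base-induced epimerisation or aldol reaction of the 1,4-keto aldehyde. Fallback: set out from 6 and close the ring by cross-coupling instead of olefination. Cross-metathesis of 6 with 9 gives (2E,6Z,10E)-13-iodo-6,10-dimethyltrideca-2,6,10-trienal F5. Acyl transfer from 18 under the step 9 conditions gives (3R,6Z,10E)-3-(5-hydroxy-5-methylhexanoyl)-13-iodo-6,10-dimethyltrideca-6,10-dienal F6. Bromination of 7 (NaH, NBS) gives methyl 2-bromo-2-[bis(2,2,2-trifluoroethoxy)phosphoryl]acetate F7, whose olefination with the aldehyde (t-BuOK, 18-crown-6, −78 °C) gives methyl (2E,5R,8Z,12E)-2-bromo-5-(5-hydroxy-5-methylhexanoyl)-15-iodo-8,12-dimethylpentadeca-2,8,12-trienoate F8, with the ester cis to the chain. Ni-catalysed intramolecular reductive cross-electrophile coupling of the alkenyl bromide with the primary iodide (NiBr2·glyme, 4,4′-di-tert-butyl-2,2′-bipyridine, Mn, DMA, syringe pump) forms the ring bond next to the ester carbon with retention of olefin geometry and comes back at 20.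

Third, step 5 (cross-metathesis). The risks are site selectivity and turnover on a triene. Fallback: set out from 8 and functionalise the terminal olefin stepwise (van Tamelen). NBS in THF/H2O gives methyl (2RS,5E,9Z)-2-[bis(2,2,2-trifluoroethoxy)phosphoryl]-13-bromo-14-hydroxy-6,10,14-trimethylpentadeca-5,9-dienoate F9. DBU closes it to methyl (2RS,5E,9Z)-2-[bis(2,2,2-trifluoroethoxy)phosphoryl]-12-(3,3-dimethyloxiran-2-yl)-6,10-dimethyldodeca-5,9-dienoate F10. Periodic acid cleaves the epoxide to methyl (2RS,5E,9Z)-2-[bis(2,2,2-trifluoroethoxy)phosphoryl]-6,10-dimethyl-13-oxotrideca-5,9-dienoate F11. Wittig two-carbon homologation with (triphenylphosphoranylidene)acetaldehyde (toluene, 80 °C) comes back at 10.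

## Further compounds

F1 | step 9 | 6-bromo-2-methylhexan-2-ol | CC(C)(O)CCCCBr
F2 | step 9 | 2-methyl-6-nitrohexan-2-ol | CC(C)(O)CCCC[N+](=O)[O-]
F3 | step 9 | methyl (2RS,5E,9Z,13R,14RS)-2-[bis(2,2,2-trifluoroethoxy)phosphoryl]-18-hydroxy-6,10,18-trimethyl-14-nitro-13-(2-oxoethyl)nonadeca-5,9-dienoate | O=CC[C@H](C(CCCC(C)(C)O)[N+](=O)[O-])CC/C(C)=C\CC/C(C)=C/CCC(P(=O)(OCC(F)(F)F)OCC(F)(F)F)C(=O)OC
F4 | step 9 | methyl (1Z,4R,7Z,11E)-4-[(1RS)-5-hydroxy-5-methyl-1-nitrohexyl]-7,11-dimethylcyclotetradeca-1,7,11-triene-1-carboxylate | [O-][N+](=O)C(CCCC(C)(C)O)[C@H]1C/C=C(\C(=O)OC)CC/C=C(\C)CC/C=C(/C)CC1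
F5 | step 10 | (2E,6Z,10E)-13-iodo-6,10-dimethyltrideca-2,6,10-trienal | O=C/C=C/CC/C(C)=C\CC/C(C)=C/CCI
F6 | step 10 | (3R,6Z,10E)-3-(5-hydroxy-5-methylhexanoyl)-13-iodo-6,10-dimethyltrideca-6,10-dienal | O=CC[C@H](C(=O)CCCC(C)(C)O)CC/C(C)=C\CC/C(C)=C/CCI
F7 | step 10 | methyl 2-bromo-2-[bis(2,2,2-trifluoroethoxy)phosphoryl]acetate | COC(=O)C(Br)P(=O)(OCC(F)(F)F)OCC(F)(F)F
F8 | step 10 | methyl (2E,5R,8Z,12E)-2-bromo-5-(5-hydroxy-5-methylhexanoyl)-15-iodo-8,12-dimethylpentadeca-2,8,12-trienoate | COC(=O)/C(Br)=C\C[C@H](C(=O)CCCC(C)(C)O)CC/C(C)=C\CC/C(C)=C/CCI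
F9 | step 5 | methyl (2RS,5E,9Z)-2-[bis(2,2,2-trifluoroethoxy)phosphoryl]-13-bromo-14-hydroxy-6,10,14-trimethylpentadeca-5,9-dienoate | COC(=O)C(CC/C=C(\C)CC/C=C(/C)CCC(Br)C(C)(C)O)P(=O)(OCC(F)(F)F)OCC(F)(F)F
F10 | step 5 | methyl (2RS,5E,9Z)-2-[bis(2,2,2-trifluoroethoxy)phosphoryl]-12-(3,3-dimethyloxiran-2-yl)-6,10-dimethyldodeca-5,9-dienoate | COC(=O)C(CC/C=C(\C)CC/C=C(/C)CCC1OC1(C)C)P(=O)(OCC(F)(F)F)OCC(F)(F)F
F11 | step 5 | methyl (2RS,5E,9Z)-2-[bis(2,2,2-trifluoroethoxy)phosphoryl]-6,10-dimethyl-13-oxotrideca-5,9-dienoate | COC(=O)C(CC/C=C(\C)CC/C=C(/C)CCC=O)P(=O)(OCC(F)(F)F)OCC(F)(F)F
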